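**Strategy.** The target is epicatechin-(4β→6)-epicatechin-(4β→6)-epicatechin. Everything rests on opening ring C of the terminal unit at C4–C4a and O1–C8a, two bonds that end on adjacent ring A carbons, i.e. on the two carbons of an aryne. In the key step the benzylic alkoxide of an open-chain, aldol-derived (2R,3R) three-carbon fragment adds to 3,5-bis(benzyloxy)benzyne at the future C8a (directed by the C5 oxygen next to C4a), and the aryl anion closes ring C on a primary tosylate. The resulting epicatechin ether is brominated at C8 and coupled at C6 with two bromine-capped C4 electrophiles made from (−)-epicatechin; hydrogenolysis completes the trimer.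

Key step: step 7

Remark: the SMILES is read as three (2R,3R)-epicatechin units joined by two 4β→6 bonds (both linking C4 centres S); flavan numbering (O1, C2, C3, C4, C4a, C5–C8, C8a; rings A, B, C) is used for every unit.

**Route**

Step 1
Reactants: 1 3,5-bis(benzyloxy)phenol
Product: 2 2-bromo-3,5-bis(benzyloxy)phenol
Conditions: NBS (1.0 equiv), CH2Cl2, −78 °C
Reagents that add atoms: N-bromosuccinimide, O=C1CCC(=O)N1Br
Why: Electrophilic aromatic bromination of an electron-rich phenol, in which NBS at low temperature should go ortho to the free hydroxyl (hydrogen-bond delivery, less hindered than the position between the two benzyloxy groups) and one equivalent limits dibromination.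

Step 2
Reactants: 2 2-bromo-3,5-bis(benzyloxy)phenol
Product: 6 3,5-bis(benzyloxy)-2-(trimethylsilyl)phenyl trifluoromethanesulfonate, via aryl trimethylsilyl ether 3 (not isolated), via ortho-lithio silyl ether 4 (not isolated), via lithium ortho-silylphenoxide 5 (not isolated)
Conditions: HMDS, THF, 65 °C, then evaporation; n-BuLi, THF, −100 → −78 °C; Tf2O, −100 °C → rt
Reagents that add atoms: hexamethyldisilazane, C[Si](C)(C)N[Si](C)(C)C; trifluoromethanesulfonic anhydride, O=S(=O)(OS(=O)(=O)C(F)(F)F)C(F)(F)F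
Why: Standard ortho-silylaryl triflate synthesis by O-silylation, bromine–lithium exchange, retro-Brook 1,3-O→C silyl shift and O-triflation, with exchange at −100 °C outrunning deprotonation of the benzyl ethers.

Step 3
Reactants: 7 (S)-4-benzyloxazolidin-2-one, 8 2-(benzyloxy)acetyl chloride
Product: 10 (S)-4-benzyl-3-[2-(benzyloxy)acetyl]oxazolidin-2-one, via lithium oxazolidinide 9 (not isolated)
Conditions: n-BuLi, THF, −78 °C; then 8, −78 → 0 °C
Reagents that add atoms: none
Why: N-acylation of the lithiated Evans auxiliary by the acid chloride, which does not involve the auxiliary stereocentre.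

Step 4
Reactants: 10 (S)-4-benzyl-3-[2-(benzyloxy)acetyl]oxazolidin-2-one, 11 3,4-bis(benzyloxy)benzaldehyde
Product: 13 (S)-4-benzyl-3-[(2S,3R)-2-(benzyloxy)-3-[3,4-bis(benzyloxy)phenyl]-3-hydroxypropanoyl]oxazolidin-2-one, via dibutylboron Z-enolate 12 (not isolated)
Conditions: Bu2BOTf, Et3N, CH2Cl2, −78 → 0 °C; 11, −78 → 0 °C; then pH 7 buffer, MeOH, H2O2, 0 °C
Reagents that add atoms: none
Why: Evans syn-aldol reaction, in which the Z-boron enolate reacts through a chair Zimmerman–Traxler transition state on the face away from the benzyl group of the (S)-auxiliary and so sets the syn (2S,3R) pair that becomes C3 and C2 of the flavan.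

Step 5
Reactants: 13 (S)-4-benzyl-3-[(2S,3R)-2-(benzyloxy)-3-[3,4-bis(benzyloxy)phenyl]-3-hydroxypropanoyl]oxazolidin-2-one
Product: 14 (1R,2R)-2-(benzyloxy)-1-[3,4-bis(benzyloxy)phenyl]propane-1,3-diol
Conditions: LiBH4, MeOH (1 equiv), THF, 0 °C
Reagents that add atoms: none
Why: Reductive cleavage of the N-acyl oxazolidinone to the primary alcohol with release of the auxiliary, which leaves both stereocentres untouched (the change 2S → 2R is only a change of CIP priorities).

Step 6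
Reactants: 14 (1R,2R)-2-(benzyloxy)-1-[3,4-bis(benzyloxy)phenyl]propane-1,3-diol
Product: 16 (2R,3R)-2-(benzyloxy)-3-[3,4-bis(benzyloxy)phenyl]-3-[(trimethylsilyl)oxy]propyl 4-methylbenzenesulfonate, via hydroxy tosylate 15 (not isolated)
Conditions: TsCl, Et3N, DMAP (cat.), CH2Cl2, 0 °C; then TMSCl, imidazole, 0 °C
Reagents that add atoms: 4-methylbenzenesulfonyl chloride, Cc1ccc(cc1)S(=O)(=O)Cl; chlorotrimethylsilane, C[Si](C)(C)Cl
Why: Sulfonylation should be selective for the primary over the hindered secondary benzylic hydroxyl, which is then capped in the same flask as a fluoride-labile trimethylsilyl ether.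

Step 7
Reactants: 16 (2R,3R)-2-(benzyloxy)-3-[3,4-bis(benzyloxy)phenyl]-3-[(trimethylsilyl)oxy]propyl 4-methylbenzenesulfonate, 6 3,5-bis(benzyloxy)-2-(trimethylsilyl)phenyl trifluoromethanesulfonate
Product: 20 (2R,3R)-3,5,7-tris(benzyloxy)-2-[3,4-bis(benzyloxy)phenyl]chromane (penta-O-benzyl-(−)-epicatechin), via potassium alkoxide 17 (not isolated), via 3,5-bis(benzyloxy)benzyne 18 (not isolated), via ortho-potassioaryl ether 19 (not isolated)
Conditions: KF, 18-crown-6, THF, −20 °C → rt, slow addition of 6 (1.5 equiv)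
Reagents that add atoms: none
Why: Proposed new method: fluoride strips both trimethylsilyl groups, so 6 collapses to aryne 18 while 16 becomes alkoxide 17 in a medium without any O–H; 17 adds to the aryne carbon remote from the flanking benzyloxy group (future C8a), and the aryl anion 19, which sits on the carbon next to that oxygen (future C4a), displaces the primary tosylate to form C4–C4a. The closest known reaction types are the fluoride-induced O-arylation of aliphatic alcohols by arynes, aryne annulations in which the aryl anion is caught by a tethered ester or enone, and the Parham cyclialkylation of ortho-lithioaryl ethers; capture of an aryne-derived aryl anion by a tethered alkyl sulfonate is the untested element. Ring C is closed by the C–C bond in a 6-exo-tet mode, after the intermolecular C–O bond has been made. No stereocentre is formed: C2 and C3 come from the aldol step and none of their bonds is broken, so the cis (2R,3R) pattern is retained. The step needs regioselective O-addition, which the C5 benzyloxy group secures through aryne distortion and inductive stabilisation of the adjacent carbanion, and it needs alkylation to outrun protonation, oxetane closure and Grob-type fragmentation, which the proton-free silyl ether/fluoride design, low temperature and slow addition of 6 are meant to secure.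

Step 8
Reactants: 20 (2R,3R)-3,5,7-tris(benzyloxy)-2-[3,4-bis(benzyloxy)phenyl]chromane
Product: 21 (2R,3R)-8-bromo-3,5,7-tris(benzyloxy)-2-[3,4-bis(benzyloxy)phenyl]chromane
Conditions: NBS (1.0 equiv), CH2Cl2, −78 → 0 °C
Reagents that add atoms: N-bromosuccinimide, O=C1CCC(=O)N1Br
Why: Electrophilic bromination of ring A at C8, the position ortho to the ring oxygen that is more accessible than C6 between two benzyloxy groups (the known preference of benzylated flavan-3-ols), which blocks C8 for the later coupling.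

Step 9
Reactants: 22 (−)-epicatechin
Product: 23 (2R,3R)-5,7-bis(benzyloxy)-2-[3,4-bis(benzyloxy)phenyl]chroman-3-ol (5,7,3',4'-tetra-O-benzyl-(−)-epicatechin)
Conditions: BnBr (4.4 equiv), K2CO3, DMF, 0 °C → rt
Reagents that add atoms: benzyl bromide, BrCc1ccccc1
Why: Williamson etherification of the four phenols under mild carbonate conditions that leave the secondary C3 hydroxyl free and should not epimerise C2.

Step 10
Reactants: 23 5,7,3',4'-tetra-O-benzyl-(−)-epicatechin
Product: 25 (2R,3R,4S)-5,7-bis(benzyloxy)-2-[3,4-bis(benzyloxy)phenyl]-4-(2-ethoxyethoxy)chroman-3-ol (4β ether), via C4 benzylic cation 24 (not isolated)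
Conditions: DDQ, 2-ethoxyethanol, CH2Cl2, rt
Reagents that add atoms: 2-ethoxyethanol, CCOCCO
Why: Oxidative benzylic C–H functionalisation, in which DDQ abstracts hydride from C4 (activated by the ring A oxygens) and the alcohol adds to cation 24 trans to the C3 hydroxyl and the C2 aryl group, which sets 4β (4S).

Step 11
Reactants: 25 (2R,3R,4S)-5,7-bis(benzyloxy)-2-[3,4-bis(benzyloxy)phenyl]-4-(2-ethoxyethoxy)chroman-3-ol
Product: 26 (2R,3R,4S)-8-bromo-5,7-bis(benzyloxy)-2-[3,4-bis(benzyloxy)phenyl]-4-(2-ethoxyethoxy)chroman-3-ol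
Conditions: NBS (1.0 equiv), CH2Cl2, −40 °C
Reagents that add atoms: N-bromosuccinimide, O=C1CCC(=O)N1Br
Why: Electrophilic bromination at C8 as in step 8, with one equivalent at low temperature so that C6–H is kept for the second coupling.

Step 12
Reactants: 25 (2R,3R,4S)-5,7-bis(benzyloxy)-2-[3,4-bis(benzyloxy)phenyl]-4-(2-ethoxyethoxy)chroman-3-ol
Product: 27 (2R,3R,4S)-6,8-dibromo-5,7-bis(benzyloxy)-2-[3,4-bis(benzyloxy)phenyl]-4-(2-ethoxyethoxy)chroman-3-ol
Conditions: NBS (2.1 equiv), CH2Cl2, 0 °C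
Reagents that add atoms: N-bromosuccinimide, O=C1CCC(=O)N1Br
Why: Twofold electrophilic bromination fills both ring A positions, which removes every nucleophilic site from the top-unit electrophile.

Step 13
Reactants: 26 (2R,3R,4S)-8-bromo-5,7-bis(benzyloxy)-2-[3,4-bis(benzyloxy)phenyl]-4-(2-ethoxyethoxy)chroman-3-ol, 21 (2R,3R)-8-bromo-3,5,7-tris(benzyloxy)-2-[3,4-bis(benzyloxy)phenyl]chromane (2.5 equiv)
Product: 29 [8-bromo-5,7,3',4'-tetra-O-benzyl-epicatechin]-(4β→6)-[8-bromo-3,5,7,3',4'-penta-O-benzyl-epicatechin], via C4 benzylic cation 28 (not isolated)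
Conditions: BF3·OEt2 (0.5 equiv), CH2Cl2, −78 → −30 °C, slow addition of 26; excess 21 recovered
Reagents that add atoms: none
Why: Lewis acid ionisation of the C4 ether gives cation 28, which undergoes Friedel–Crafts attack by C6 of 21 (its only free ring A position) on the face trans to the C3 hydroxyl and C2 aryl group, setting the 4β (4R) interflavan bond, while excess 21 should outcompete C6 of 26 and of the product.

Step 14
Reactants: 27 (2R,3R,4S)-6,8-dibromo-5,7-bis(benzyloxy)-2-[3,4-bis(benzyloxy)phenyl]-4-(2-ethoxyethoxy)chroman-3-ol (1.5 equiv), 29 bromine-capped dimer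
Product: 31 [6,8-dibromo-5,7,3',4'-tetra-O-benzyl-epicatechin]-(4β→6)-[8-bromo-5,7,3',4'-tetra-O-benzyl-epicatechin]-(4β→6)-[8-bromo-3,5,7,3',4'-penta-O-benzyl-epicatechin], via C4 benzylic cation 30 (not isolated)
Conditions: BF3·OEt2 (0.5 equiv), CH2Cl2, −40 → 0 °C
Reagents that add atoms: none
Why: The same ionisation/Friedel–Crafts coupling, in which 27 cannot act as a nucleophile, C6 of the middle unit is the only unsubstituted ring A carbon of 29, and attack anti to the C3 hydroxyl of cation 30 again gives the 4β (4S) bond.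

Step 15
Reactants: 31 protected trimer
Product: 32 epicatechin-(4β→6)-epicatechin-(4β→6)-epicatechin (CNP0163146.2)
Conditions: H2 (1 atm), Pd(OH)2/C, Et3N (4 equiv), THF/MeOH/H2O, rt
Reagents that add atoms: none
Why: Catalytic hydrogenolysis should cleave the thirteen benzyl ethers and hydrodehalogenate the four aryl bromides, with Et3N buffering the HBr so that the acid-labile interflavan bonds and the stereocentres stay intact.

**Compound list**

1 | 3,5-bis(benzyloxy)phenol | Oc1cc(OCc2ccccc2)cc(OCc2ccccc2)c1 | starting material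
2 | 2-bromo-3,5-bis(benzyloxy)phenol | Oc1cc(OCc2ccccc2)cc(OCc2ccccc2)c1Br | intermediate
3 | [2-bromo-3,5-bis(benzyloxy)phenoxy]trimethylsilane | C[Si](C)(C)Oc1cc(OCc2ccccc2)cc(OCc2ccccc2)c1Br | intermediate
4 | [2,4-bis(benzyloxy)-6-(trimethylsilyloxy)phenyl]lithium | C[Si](C)(C)Oc1cc(OCc2ccccc2)cc(OCc2ccccc2)c1[Li] | intermediate
5 | lithium 3,5-bis(benzyloxy)-2-(trimethylsilyl)phenoxide | [Li+].[O-]c1cc(OCc2ccccc2)cc(OCc2ccccc2)c1[Si](C)(C)C | intermediate
6 | 3,5-bis(benzyloxy)-2-(trimethylsilyl)phenyl trifluoromethanesulfonate | C[Si](C)(C)c1c(OCc2ccccc2)cc(OCc2ccccc2)cc1OS(=O)(=O)C(F)(F)F | intermediate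
7 | (S)-4-benzyloxazolidin-2-one | O=C1OC[C@H](Cc2ccccc2)N1 | starting material
8 | 2-(benzyloxy)acetyl chloride | O=C(Cl)COCc1ccccc1 | starting material
9 | lithium (S)-4-benzyl-2-oxooxazolidin-3-ide | [Li+].O=C1OC[C@H](Cc2ccccc2)[N-]1 | intermediate
10 | (S)-4-benzyl-3-[2-(benzyloxy)acetyl]oxazolidin-2-one | O=C(COCc1ccccc1)N1C(=O)OC[C@@H]1Cc1ccccc1 | intermediate
11 | 3,4-bis(benzyloxy)benzaldehyde | O=Cc1ccc(OCc2ccccc2)c(OCc2ccccc2)c1 | starting material
12 | dibutylboron (Z)-enolate of 10 | CCCCB(CCCC)O/C(N1C(=O)OC[C@@H]1Cc1ccccc1)=C\OCc1ccccc1 | intermediate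
13 | (S)-4-benzyl-3-[(2S,3R)-2-(benzyloxy)-3-[3,4-bis(benzyloxy)phenyl]-3-hydroxypropanoyl]oxazolidin-2-one | O=C([C@@H](OCc1ccccc1)[C@H](O)c1ccc(OCc2ccccc2)c(OCc2ccccc2)c1)N1C(=O)OC[C@@H]1Cc1ccccc1 | intermediate
14 | (1R,2R)-2-(benzyloxy)-1-[3,4-bis(benzyloxy)phenyl]propane-1,3-diol | OC[C@@H](OCc1ccccc1)[C@H](O)c1ccc(OCc2ccccc2)c(OCc2ccccc2)c1 | intermediate
15 | (2R,3R)-2-(benzyloxy)-3-[3,4-bis(benzyloxy)phenyl]-3-hydroxypropyl 4-methylbenzenesulfonate | Cc1ccc(cc1)S(=O)(=O)OC[C@@H](OCc1ccccc1)[C@H](O)c1ccc(OCc2ccccc2)c(OCc2ccccc2)c1 | intermediate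
16 | (2R,3R)-2-(benzyloxy)-3-[3,4-bis(benzyloxy)phenyl]-3-[(trimethylsilyl)oxy]propyl 4-methylbenzenesulfonate | Cc1ccc(cc1)S(=O)(=O)OC[C@@H](OCc1ccccc1)[C@H](O[Si](C)(C)C)c1ccc(OCc2ccccc2)c(OCc2ccccc2)c1 | intermediate
17 | potassium alkoxide of 15 | [K+].Cc1ccc(cc1)S(=O)(=O)OC[C@@H](OCc1ccccc1)[C@H]([O-])c1ccc(OCc2ccccc2)c(OCc2ccccc2)c1 | intermediate
18 | 3,5-bis(benzyloxy)benzyne | C1#CC(OCc2ccccc2)=CC(OCc2ccccc2)=C1 | intermediate
19 | aryl ether of 15 with 3,5-bis(benzyloxy)phenyl on the benzylic oxygen, potassiated at the ring carbon between the ether oxygen and a benzyloxy group | Cc1ccc(cc1)S(=O)(=O)OC[C@@H](OCc1ccccc1)[C@H](Oc1cc(OCc2ccccc2)cc(OCc2ccccc2)c1[K])c1ccc(OCc2ccccc2)c(OCc2ccccc2)c1 | intermediate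
20 | (2R,3R)-3,5,7-tris(benzyloxy)-2-[3,4-bis(benzyloxy)phenyl]chromane (penta-O-benzyl-(−)-epicatechin) | c1ccccc1COc1cc(OCc2ccccc2)c2c(c1)O[C@H](c1ccc(OCc3ccccc3)c(OCc3ccccc3)c1)[C@H](OCc1ccccc1)C2 | intermediate
21 | (2R,3R)-8-bromo-3,5,7-tris(benzyloxy)-2-[3,4-bis(benzyloxy)phenyl]chromane | c1ccccc1COc1cc(OCc2ccccc2)c2c(c1Br)O[C@H](c1ccc(OCc3ccccc3)c(OCc3ccccc3)c1)[C@H](OCc1ccccc1)C2 | intermediate
22 | (−)-epicatechin, (2R,3R) | Oc1cc(O)c2c(c1)O[C@H](c1ccc(O)c(O)c1)[C@H](O)C2 | starting material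
23 | 5,7,3',4'-tetra-O-benzyl-(−)-epicatechin, (2R,3R) | c1ccccc1COc1cc(OCc2ccccc2)c2c(c1)O[C@H](c1ccc(OCc3ccccc3)c(OCc3ccccc3)c1)[C@H](O)C2 | intermediate
24 | C4 benzylic cation of 23 | c1ccccc1COc1cc(OCc2ccccc2)c2c(c1)O[C@H](c1ccc(OCc3ccccc3)c(OCc3ccccc3)c1)[C@H](O)[CH+]2 | intermediate
25 | (2R,3R,4S)-5,7-bis(benzyloxy)-2-[3,4-bis(benzyloxy)phenyl]-4-(2-ethoxyethoxy)chroman-3-ol (4β) | c1ccccc1COc1cc(OCc2ccccc2)c2c(c1)O[C@H](c1ccc(OCc3ccccc3)c(OCc3ccccc3)c1)[C@H](O)[C@H]2OCCOCC | intermediate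
26 | (2R,3R,4S)-8-bromo-5,7-bis(benzyloxy)-2-[3,4-bis(benzyloxy)phenyl]-4-(2-ethoxyethoxy)chroman-3-ol | c1ccccc1COc1cc(OCc2ccccc2)c2c(c1Br)O[C@H](c1ccc(OCc3ccccc3)c(OCc3ccccc3)c1)[C@H](O)[C@H]2OCCOCC | intermediate
27 | (2R,3R,4S)-6,8-dibromo-5,7-bis(benzyloxy)-2-[3,4-bis(benzyloxy)phenyl]-4-(2-ethoxyethoxy)chroman-3-ol | c1ccccc1COc1c(Br)c(OCc2ccccc2)c2c(c1Br)O[C@H](c1ccc(OCc3ccccc3)c(OCc3ccccc3)c1)[C@H](O)[C@H]2OCCOCC | intermediate
28 | C4 benzylic cation of 26 | c1ccccc1COc1cc(OCc2ccccc2)c2c(c1Br)O[C@H](c1ccc(OCc3ccccc3)c(OCc3ccccc3)c1)[C@H](O)[CH+]2 | intermediate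
29 | [8-bromo-5,7,3',4'-tetra-O-benzyl-epicatechin]-(4β→6)-[8-bromo-3,5,7,3',4'-penta-O-benzyl-epicatechin] | c1c(OCc5ccccc5)c(Br)c2c(c1OCc5ccccc5)[C@H](c3c(OCc5ccccc5)c(Br)c4c(c3OCc5ccccc5)C[C@@H](OCc5ccccc5)[C@@H](c6ccc(OCc5ccccc5)c(OCc5ccccc5)c6)O4)[C@@H](O)[C@@H](c6ccc(OCc5ccccc5)c(OCc5ccccc5)c6)O2 | intermediate
30 | C4 benzylic cation of 27 | c1ccccc1COc1c(Br)c(OCc2ccccc2)c2c(c1Br)O[C@H](c1ccc(OCc3ccccc3)c(OCc3ccccc3)c1)[C@H](O)[CH+]2 | intermediate
31 | [6,8-dibromo-5,7,3',4'-tetra-O-benzyl-epicatechin]-(4β→6)-[8-bromo-5,7,3',4'-tetra-O-benzyl-epicatechin]-(4β→6)-[8-bromo-3,5,7,3',4'-penta-O-benzyl-epicatechin] | c5ccccc5COc1c(Br)c(OCc5ccccc5)c2c(c1Br)O[C@H](c6ccc(OCc5ccccc5)c(OCc5ccccc5)c6)[C@H](O)[C@H]2c1c(OCc5ccccc5)c(Br)c2c(c1OCc5ccccc5)[C@H](c3c(OCc5ccccc5)c(Br)c4c(c3OCc5ccccc5)C[C@@H](OCc5ccccc5)[C@@H](c6ccc(OCc5ccccc5)c(OCc5ccccc5)c6)O4)[C@@H](O)[C@@H](c6ccc(OCc5ccccc5)c(OCc5ccccc5)c6)O2 | intermediate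
32 | epicatechin-(4β→6)-epicatechin-(4β→6)-epicatechin (CNP0163146.2) | Oc1cc(O)c2c(c1)O[C@H](c1ccc(O)c(O)c1)[C@H](O)[C@H]2c1c(O)cc2c(c1O)[C@H](c1c(O)cc3c(c1O)C[C@@H](O)[C@@H](c1ccc(O)c(O)c1)O3)[C@@H](O)[C@@H](c1ccc(O)c(O)c1)O2 | target

**Summary**

Total step count: 15. Longest linear sequence: 9 steps (steps 3, 4, 5, 6, 7, 8, 13, 14, 15).

Steps most likely to fail:

1. Step 7 (bears the label). The aryl anion may be protonated before it alkylates, or the alkoxide may close to an oxetane or fragment before it meets the aryne. Fallback with known chemistry, making the same two bonds in two operations: 1,3,5-trifluorobenzene is treated with sodium benzyloxide (BnOH, NaH, NMP, 80 °C) to give 1,3-bis(benzyloxy)-5-fluorobenzene F1. Ortho-lithiation between fluorine and benzyloxy (n-BuLi, THF, −78 °C) gives [2,4-bis(benzyloxy)-6-fluorophenyl]lithium F2, which is transmetalated with MgBr2·OEt2 to [2,4-bis(benzyloxy)-6-fluorophenyl]magnesium bromide F3. F3 is coupled under Li2CuCl4 catalysis (THF, −20 → 0 °C) with hydroxy tosylate 15, which is isolated when the silylation of step 6 is left out; one extra equivalent of F3 takes up the hydroxyl proton. This gives (1R,2R)-2-(benzyloxy)-3-[2,4-bis(benzyloxy)-6-fluorophenyl]-1-[3,4-bis(benzyloxy)phenyl]propan-1-ol F4, which holds the C4–C4a bond. Intramolecular SNAr (NaH, DMF, 80 °C), in which the benzylic alkoxide displaces the fluoride that sits meta to both benzyloxy groups, forms O1–C8a and returns to the route at 20.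

2. Step 13. The electrophile 26 may self-condense through its own C6, and the product dimer may add a second cation. Fallback by reversed coupling order under orthogonal activation, setting out from 26 and 27 and replacing steps 13 and 14: 26 is converted with 2,6-dimethylbenzenethiol and BF3·OEt2 (CH2Cl2, −78 °C) into the 4β-(2,6-dimethylphenylthio) ether F5, which is inert to BF3·OEt2 at low temperature and has C6–H as its only nucleophilic position. BF3·OEt2-promoted coupling of F5 with the fully capped electrophile 27 gives the top–middle thio dimer F6, which has no free ring A carbon. Thiophilic activation of F6 with AgBF4 (THF, 0 °C) in the presence of 21 proceeds through the C4 cation F7 and returns to the route at 31. Both couplings then use a monomeric nucleophile, which also avoids the hindered coupling of step 14.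

3. Step 15. Hydrogenolysis may stop short of full debenzylation, and HBr released during hydrodebromination may cleave the interflavan bonds. Fallback in two stages, setting out from 31: radical debromination (Bu3SnH, AIBN, toluene, 90 °C) gives the bromine-free tridecabenzyl trimer F8, which is then hydrogenolysed under neutral conditions (H2, Pd(OH)2/C, THF/MeOH/H2O) to return at 32.

**Further compounds**

F1 | step 7 | 1,3-bis(benzyloxy)-5-fluorobenzene | Fc1cc(OCc2ccccc2)cc(OCc2ccccc2)c1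
F2 | step 7 | [2,4-bis(benzyloxy)-6-fluorophenyl]lithium | [Li]c1c(F)cc(OCc2ccccc2)cc1OCc1ccccc1
F3 | step 7 | [2,4-bis(benzyloxy)-6-fluorophenyl]magnesium bromide | Br[Mg]c1c(F)cc(OCc2ccccc2)cc1OCc1ccccc1
F4 | step 7 | (1R,2R)-2-(benzyloxy)-3-[2,4-bis(benzyloxy)-6-fluorophenyl]-1-[3,4-bis(benzyloxy)phenyl]propan-1-ol | Fc1cc(OCc2ccccc2)cc(OCc2ccccc2)c1C[C@@H](OCc1ccccc1)[C@H](O)c1ccc(OCc2ccccc2)c(OCc2ccccc2)c1
F5 | step 13 | (2R,3S)-8-bromo-5,7-bis(benzyloxy)-2-[3,4-bis(benzyloxy)phenyl]-4β-[(2,6-dimethylphenyl)thio]chroman-3-ol | c1ccccc1COc1cc(OCc2ccccc2)c2c(c1Br)O[C@H](c1ccc(OCc3ccccc3)c(OCc3ccccc3)c1)[C@H](O)[C@H]2Sc1c(C)cccc1C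
F6 | step 13 | [6,8-dibromo-5,7,3',4'-tetra-O-benzyl-epicatechin]-(4β→6)-[8-bromo-5,7,3',4'-tetra-O-benzyl-4β-(2,6-dimethylphenylthio)epicatechin] | c5ccccc5COc1c(Br)c(OCc5ccccc5)c2c(c1Br)O[C@H](c6ccc(OCc5ccccc5)c(OCc5ccccc5)c6)[C@H](O)[C@H]2c1c(OCc5ccccc5)c(Br)c2c(c1OCc5ccccc5)[C@H](Sc3c(C)cccc3C)[C@@H](O)[C@@H](c6ccc(OCc5ccccc5)c(OCc5ccccc5)c6)O2
F7 | step 13 | C4 benzylic cation of F6 (middle unit) | c5ccccc5COc1c(Br)c(OCc5ccccc5)c2c(c1Br)O[C@H](c6ccc(OCc5ccccc5)c(OCc5ccccc5)c6)[C@H](O)[C@H]2c1c(OCc5ccccc5)c(Br)c2c(c1OCc5ccccc5)[CH+][C@@H](O)[C@@H](c6ccc(OCc5ccccc5)c(OCc5ccccc5)c6)O2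
F8 | step 15 | [5,7,3',4'-tetra-O-benzyl-epicatechin]-(4β→6)-[5,7,3',4'-tetra-O-benzyl-epicatechin]-(4β→6)-[3,5,7,3',4'-penta-O-benzyl-epicatechin] | c5ccccc5COc1cc(OCc5ccccc5)c2c(c1)O[C@H](c6ccc(OCc5ccccc5)c(OCc5ccccc5)c6)[C@H](O)[C@H]2c1c(OCc5ccccc5)cc2c(c1OCc5ccccc5)[C@H](c3c(OCc5ccccc5)cc4c(c3OCc5ccccc5)C[C@@H](OCc5ccccc5)[C@@H](c6ccc(OCc5ccccc5)c(OCc5ccccc5)c6)O4)[C@@H](O)[C@@H](c6ccc(OCc5ccccc5)c(OCc5ccccc5)c6)O2
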